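C5–OH is traced back to a 5-O-methyl ether. The retrosynthesis then cuts O1–C8a (ring C), C3–C4 (joins the two halves), C5–O on ring A, and C2–C1' on ring B.
Forward: rings A and B are bought as methyl syringate and 1,2,4-trimethoxybenzene. Ring B is acylated with the C2–C3 unit, ring A gains its C5 oxygen by bromination and copper-catalysed methoxylation, a Claisen condensation makes C3–C4, and ring C, the only ring built, closes last.
Enabling feature: on ring A the O7 phenol lies between the 6- and 8-methoxy groups and para to C4a, which carries the C4 carbonyl. Oxidation of such a 4-acyl-2,6-dimethoxyphenol in methanol gives a masked o-benzoquinone, in which the C8a–H carbon becomes an acceptor for the enol oxygen that ends as O1.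
The 5-methoxy group passes through the closure as a spectator. It leaves C8a as the only C–H of ring A, crowds the dienone against dimerisation, and leaves the product no ring-A C–H to oxidise further.
Stereochemistry: the target has no stereocentre. The CH(OMe) carbon of the open-chain diketones is racemic, labile and ends as sp2 C3.

Key step: step 7

Assumption: the target has no stereogenic element (no stereocentre, and the C2–C1' axis is not expected to be configurationally stable), so the achiral compound as drawn is the single species required.

Step 1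
Reactants: 1 1,2,4-trimethoxybenzene; 2 methoxyacetyl chloride
Product: 3 2-methoxy-1-(2,4,5-trimethoxyphenyl)ethan-1-one
Conditions: SnCl4 (1.1 equiv), CH2Cl2, −20 → 0 °C; aq. HCl work-up
Reagents that add atoms: none
Why: Friedel–Crafts acylation at C5 of 1, the only unflanked position that is para to one methoxy group and ortho to another; the mild Lewis acid at low temperature should let this very nucleophilic arene take the acyl chloride complex before it loses CO or strips the ortho methyl ether.

Step 2
Reactants: 4 methyl syringate (methyl 4-hydroxy-3,5-dimethoxybenzoate)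
Product: 5 methyl 4-(benzyloxy)-3,5-dimethoxybenzoate
Conditions: BnBr (1.1 equiv), K2CO3 (1.5 equiv), DMF, 60 °C
Reagents that add atoms: benzyl bromide, BrCc1ccccc1
Why: Williamson ether synthesis on the only acidic OH, which masks the phenol whose phenoxide would otherwise deactivate the ester as an acyl donor in step 5.

Step 3
Reactants: 5 methyl 4-(benzyloxy)-3,5-dimethoxybenzoate
Product: 6 methyl 4-(benzyloxy)-2-bromo-3,5-dimethoxybenzoate
Conditions: NBS (1.05 equiv), MeCN, 0 °C → rt, dark
Reagents that add atoms: N-bromosuccinimide, O=C1CCC(=O)N1Br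
Why: Electrophilic aromatic bromination at one of two equivalent free positions, each ortho to one methoxy group and para to the other; the first bromine crowds and deactivates the ring, so one equivalent should stop at the monobromide, and ionic conditions spare the benzylic CH2.

Step 4
Reactants: 6 methyl 4-(benzyloxy)-2-bromo-3,5-dimethoxybenzoate
Product: 7 methyl 4-(benzyloxy)-2,3,5-trimethoxybenzoate
Conditions: NaOMe (4 equiv), CuBr (15 mol %), MeOH–DMF, 100 °C
Reagents that add atoms: sodium methoxide, [Na+].[O-]C
Why: Ullmann-type copper(I)-catalysed methoxylation of an aryl bromide, a standard entry to polymethoxyarenes; the ortho ester can hold copper near the C–Br bond, methoxide can only exchange the methyl ester degenerately, and the benzyl ether is inert to base.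

Step 5
Reactants: 3 2-methoxy-1-(2,4,5-trimethoxyphenyl)ethan-1-one; 7 methyl 4-(benzyloxy)-2,3,5-trimethoxybenzoate
Product: 8 1-[4-(benzyloxy)-2,3,5-trimethoxyphenyl]-2-methoxy-3-(2,4,5-trimethoxyphenyl)propane-1,3-dione (racemic)
Conditions: NaH (2.5 equiv), THF, reflux; then 1 M HCl, 0 °C
Reagents that add atoms: none
Why: Crossed Claisen condensation in which only 3 can enolise and only 7 can donate an acyl group, driven by irreversible deprotonation of the diketone; the new CH(OMe) centre is racemic and labile, which does not matter because it becomes sp2 in step 7.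

Step 6
Reactants: 8 1-[4-(benzyloxy)-2,3,5-trimethoxyphenyl]-2-methoxy-3-(2,4,5-trimethoxyphenyl)propane-1,3-dione
Product: 9 1-(4-hydroxy-2,3,5-trimethoxyphenyl)-2-methoxy-3-(2,4,5-trimethoxyphenyl)propane-1,3-dione (racemic)
Conditions: H2 (1 atm), 10 % Pd/C, EtOAc, rt
Reagents that add atoms: none
Why: Catalytic hydrogenolysis of a benzyl aryl ether under neutral conditions, which should not reduce the electron-rich aryl ketones or touch the methyl ethers.

Step 7
Reactants: 9 1-(4-hydroxy-2,3,5-trimethoxyphenyl)-2-methoxy-3-(2,4,5-trimethoxyphenyl)propane-1,3-dione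
Product: 11 7-hydroxy-3,5,6,8,2',4',5'-heptamethoxyflavone, via masked o-benzoquinone monoketal 10 (not isolated)
Conditions: (i) RVC anode, Pt cathode, undivided cell, Et4NOTs (0.1 M), 2,6-lutidine (3 equiv), MeOH (0.02 M in 9), 0 °C, anode held at the first (phenol) wave, ca. +0.7 V vs Ag/AgCl, 2.1 F/mol; (ii) current off, MeOH evaporated cold, MeCN, DBU (1.5 equiv), 0 °C → rt; (iii) AcOH
Reagents that add atoms: methanol, CO
Why: Proposed new method: two-electron oxidation of the lutidine-buffered ring-A phenol gives a phenoxenium ion that methanol captures at the methoxy-bearing ortho carbon next to the lone ring C–H (the para carbon is disfavoured by its acyl group), and the resulting 6,6-dimethoxycyclohexa-2,4-dienone 10 can build up because the 2-methoxy-1,3-diketone is little enolised and is not ionised by lutidine. Once the current is off and methanol is removed, DBU forms the diketone enolate, whose oxygen on the trimethoxyphenyl side adds to that CH carbon (δ to the dienone carbonyl and β to the C4 carbonyl) to make O1–C8a, and loss of methanol across C8a–H/C8–OMe restores the arene with its 8-methoxy group. Ring C closes in the 6-endo-trig mode, since both carbons of the attacked C4a=C8a double bond lie in the new ring, whereas attack through the enolate carbon would need a four-membered ring. The closest known reaction types are the anodic or iodine(III) oxidation of 2-methoxyphenols to masked o-benzoquinones and the addition of tethered or external nucleophiles to such ketals with rearomatisation; closure of a pyranone by a diketone enolate oxygen in this way is not known. The step needs oxidation of ring A only, which the substrate secures by carrying its sole phenol there (that wave lies well below the wave of the neutral trimethoxyphenyl ketone), and separating electrolysis from closure in time keeps both the enolate and the product phenol away from a live anode. No stereocentre is formed (the labile CH(OMe) carbon becomes sp2 C3) and regiochemistry is fixed because C8a is the only C–H of ring A, the isomeric ketal at the other methoxy-bearing carbon leading to the same flavone by β-attack and vinylogous loss of methanol.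

Step 8
Reactants: 11 7-hydroxy-3,5,6,8,2',4',5'-heptamethoxyflavone
Product: 12 5,7-dihydroxy-3,6,8,2',4',5'-hexamethoxyflavone
Conditions: BCl3 (2.5 equiv), CH2Cl2, −78 → −10 °C; H2O work-up
Reagents that add atoms: none
Why: Chelation-controlled aryl methyl ether cleavage, in which boron bound to the C4 carbonyl reaches the peri 5-methoxy oxygen through a six-membered chelate and chloride removes that methyl group; the 3-methoxy group could form only a five-membered chelate, the other five ethers have no carbonyl neighbour, and the extra BCl3 covers the free O7–H.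

Compound list
1 | 1,2,4-trimethoxybenzene | COc1ccc(OC)c(OC)c1 | starting material
2 | methoxyacetyl chloride | COCC(=O)Cl | starting material
3 | 2-methoxy-1-(2,4,5-trimethoxyphenyl)ethan-1-one | COCC(=O)c1cc(OC)c(OC)cc1OC | intermediate
4 | methyl syringate (methyl 4-hydroxy-3,5-dimethoxybenzoate) | COC(=O)c1cc(OC)c(O)c(OC)c1 | starting material
5 | methyl 4-(benzyloxy)-3,5-dimethoxybenzoate | COC(=O)c1cc(OC)c(OCc2ccccc2)c(OC)c1 | intermediate
6 | methyl 4-(benzyloxy)-2-bromo-3,5-dimethoxybenzoate | COC(=O)c1cc(OC)c(OCc2ccccc2)c(OC)c1Br | intermediate
7 | methyl 4-(benzyloxy)-2,3,5-trimethoxybenzoate | COC(=O)c1cc(OC)c(OCc2ccccc2)c(OC)c1OC | intermediate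
8 | 1-[4-(benzyloxy)-2,3,5-trimethoxyphenyl]-2-methoxy-3-(2,4,5-trimethoxyphenyl)propane-1,3-dione (racemic, labile centre) | COC(C(=O)c1cc(OC)c(OCc2ccccc2)c(OC)c1OC)C(=O)c1cc(OC)c(OC)cc1OC | intermediate
9 | 1-(4-hydroxy-2,3,5-trimethoxyphenyl)-2-methoxy-3-(2,4,5-trimethoxyphenyl)propane-1,3-dione (racemic, labile centre) | COC(C(=O)c1cc(OC)c(O)c(OC)c1OC)C(=O)c1cc(OC)c(OC)cc1OC | intermediate
10 | 2-methoxy-1-(3,3,5,6-tetramethoxy-4-oxocyclohexa-1,5-dien-1-yl)-3-(2,4,5-trimethoxyphenyl)propane-1,3-dione (masked o-benzoquinone monoketal, racemic, not isolated) | COC(C(=O)C1=CC(OC)(OC)C(=O)C(OC)=C1OC)C(=O)c1cc(OC)c(OC)cc1OC | intermediate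
11 | 7-hydroxy-3,5,6,8,2',4',5'-heptamethoxyflavone | COc1cc(OC)c(-c2oc3c(OC)c(O)c(OC)c(OC)c3c(=O)c2OC)cc1OC | intermediate
12 | 5,7-dihydroxy-3,6,8,2',4',5'-hexamethoxyflavone | COc1cc(OC)c(-c2oc3c(OC)c(O)c(OC)c(O)c3c(=O)c2OC)cc1OC | target

Total step count: 8. Longest linear sequence: 7 steps (4 → 5 → 6 → 7 → 8 → 9 → 11 → 12).

Steps most likely to fail

**Step 7 (labelled step).**
- What may go wrong: the dienone may dimerise by Diels–Alder reaction while it accumulates. Base may cleave it at the acyl bond before the enolate oxygen reaches C8a. Residual methanol may add in place of the enolate.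
- The fallback uses known chemistry and makes O1–C8a by copper-catalysed O-arylation of a C–Br bond instead of by C–H oxidation. It sets out from bromide 6 (with ketone 3) and returns to the route at 12.
- Crossed Claisen condensation of 3 with 6 (NaH, THF, reflux) should give 1-[4-(benzyloxy)-2-bromo-3,5-dimethoxyphenyl]-2-methoxy-3-(2,4,5-trimethoxyphenyl)propane-1,3-dione F1.
- Intramolecular Ullmann-type O-arylation of its enolate (CuI cat., K2CO3, DMF, 100 °C), a known flavone closure for 1-(2-haloaryl)-1,3-diketones, should give 7-(benzyloxy)-3,6,8,2',4',5'-hexamethoxyflavone F2.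
- Ketone-directed ruthenium(II)-catalysed C5–H hydroxylation, a reaction type known for flavones ([RuCl2(p-cymene)]2 cat., PhI(OCOCF3)2, DCE, 80 °C, aqueous work-up to hydrolyse the first-formed trifluoroacetate), should give 7-(benzyloxy)-5-hydroxy-3,6,8,2',4',5'-hexamethoxyflavone F3.
- Hydrogenolysis (H2, Pd/C, EtOAc) then delivers 12, so steps 4 to 8 are bypassed.

**Step 5.**
- What may go wrong: acyl transfer to the ortho-substituted, electron-rich ester may be slow. Retro-Claisen scrambling by methoxide and self-condensation of the ketone could then take over.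
- The fallback replaces ester acylation by an aldol addition at the aldehyde oxidation level, followed by oxidation. It sets out from 7 and returns at 8.
- Reduction (LiAlH4, THF, 0 °C) should give [4-(benzyloxy)-2,3,5-trimethoxyphenyl]methanol F4.
- Oxidation (MnO2, CH2Cl2) should give 4-(benzyloxy)-2,3,5-trimethoxybenzaldehyde F5.
- Addition of the lithium enolate of 3 (LDA, THF, −78 °C) should give 3-[4-(benzyloxy)-2,3,5-trimethoxyphenyl]-3-hydroxy-2-methoxy-1-(2,4,5-trimethoxyphenyl)propan-1-one F6 as a mixture of diastereomers, which does not matter.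
- Dess–Martin oxidation converts this to 8.

**Step 8.**
- What may go wrong: site selectivity may be lost. Boron held on O7 or on the freed O5 may go on to cleave the neighbouring 6- or 8-methyl ether, or the 3-methyl ether may be taken through the five-membered chelate.
- The fallback removes the free phenol before the cleavage and uses a different Lewis acid. It sets out from 11 and returns at 12.
- Acetylation (Ac2O, pyridine) should give 7-acetoxy-3,5,6,8,2',4',5'-heptamethoxyflavone F7.
- Aluminium chloride in acetonitrile, which is carbonyl-chelating and now has no phenol to bind, should cleave only the peri ether to give 7-acetoxy-5-hydroxy-3,6,8,2',4',5'-hexamethoxyflavone F8.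
- Methanolysis of the acetate (K2CO3 cat., MeOH, rt) gives 12.

Further compounds
F1 | step 7 | 1-[4-(benzyloxy)-2-bromo-3,5-dimethoxyphenyl]-2-methoxy-3-(2,4,5-trimethoxyphenyl)propane-1,3-dione (racemic) | COC(C(=O)c1cc(OC)c(OCc2ccccc2)c(OC)c1Br)C(=O)c1cc(OC)c(OC)cc1OC
F2 | step 7 | 7-(benzyloxy)-3,6,8,2',4',5'-hexamethoxyflavone | COc1cc(OC)c(-c2oc3c(OC)c(OCc4ccccc4)c(OC)cc3c(=O)c2OC)cc1OC
F3 | step 7 | 7-(benzyloxy)-5-hydroxy-3,6,8,2',4',5'-hexamethoxyflavone | COc1cc(OC)c(-c2oc3c(OC)c(OCc4ccccc4)c(OC)c(O)c3c(=O)c2OC)cc1OC
F4 | step 5 | [4-(benzyloxy)-2,3,5-trimethoxyphenyl]methanol | COc1cc(CO)c(OC)c(OC)c1OCc1ccccc1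
F5 | step 5 | 4-(benzyloxy)-2,3,5-trimethoxybenzaldehyde | COc1cc(C=O)c(OC)c(OC)c1OCc1ccccc1
F6 | step 5 | 3-[4-(benzyloxy)-2,3,5-trimethoxyphenyl]-3-hydroxy-2-methoxy-1-(2,4,5-trimethoxyphenyl)propan-1-one (racemic mixture of diastereomers) | COC(C(O)c1cc(OC)c(OCc2ccccc2)c(OC)c1OC)C(=O)c1cc(OC)c(OC)cc1OC
F7 | step 8 | 7-acetoxy-3,5,6,8,2',4',5'-heptamethoxyflavone | COc1cc(OC)c(-c2oc3c(OC)c(OC(C)=O)c(OC)c(OC)c3c(=O)c2OC)cc1OC
F8 | step 8 | 7-acetoxy-5-hydroxy-3,6,8,2',4',5'-hexamethoxyflavone | COc1cc(OC)c(-c2oc3c(OC)c(OC(C)=O)c(OC)c(O)c3c(=O)c2OC)cc1OC
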